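Compound numbers used throughout: 1 2,4,6-trihydroxypropiophenone; 2 its 4-O-methyl ether; 3 iodoethane; 4 the 2-O-ethyl ether of 2; 5 triisopropylsilyl triflate; 6 the silylated ketone; 7 its trifluoroacetyl derivative (not isolated); 8 the diazo ketone; 9 the cis chromanone; 10 its 8-iodide; 11 ethyl (E)-3-(tributylstannyl)acrylate; 12 the aryl acrylate; 13 phenylboronic acid; 14 the 3-aryl-3-phenylpropanoate; 15 the 5-phenol; 16 its 6-iodide; 17 prenyltributylstannane; 18 the prenylated ester; 19 its trimethylstannyl ester (not isolated); 20 the target.

## Analysis of the target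

The target 20 is a chroman-4-one: an aromatic ring A (C4a, C5 to C8, C8a) fused to a dihydropyranone ring B (O1, C2, C3, C4). Ring A is fully substituted, with a hydroxyl at C5 hydrogen-bonded to the C4 carbonyl, a prenyl group at C6, a methoxy group at C7 and a 2-carboxy-1-phenylethyl group at C8, so every aromatic carbon has to be addressed regioselectively. There are three stereocentres: C2 (S) and C3 (R) carry cis methyl groups on ring B, and the benzylic carbon of the side chain (R) is remote from ring B and has no conformational tie to it, so it needs reagent control. The cis-2,3-dimethyl arrangement is the less stable one: C3 is alpha to the ketone and O1 is beta to it, so base converts it to the trans isomer by enolisation or by ring opening and reclosure. The prenyl group next to a free phenol cyclises under acid and reacts with electrophilic halogen, and the carboxylic acid must be unmasked without strong acid or base. The difficulty is therefore a hexasubstituted benzene combined with a kinetic stereodiad that tolerates no base after it is made. The strategy rests on the C2–C3 bond: C2 is an ether carbon bearing one hydrogen and a methyl group, and C3 is the carbon alpha to the C4 ketone. The bond therefore joins an alpha-keto carbene carbon to an oxygen-activated methylene, and ring B can be closed by C–H insertion under neutral conditions.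

## Retrosynthetic reasoning

**20 to 18.** The acid is carried as its ethyl ester and released last, through the stannyl ester 19. A free acid would protonate the allylic stannane of the preceding coupling, and a neutral organotin hydroxide can cleave the ester without touching C3 or the prenyl group.

**18 to 16 and 17.** The C6–CH2 bond is cut. The prenyl group is the most fragile substituent (acid, electrophilic iodine), so it is the last carbon fragment to go on. The forward reaction must be a neutral cross-coupling of the aryl iodide 16 with the stannane 17 that keeps the allyl unit linear.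

**16 to 15 to 14.** The C6–I bond and then the O5–Si bond are cut. C6 is reached only once O5 is a free phenol and C8 is occupied; it is then the single open position of ring A. Removal of the silyl group from 14 must be buffered so that no free base meets C3.

**14 to 12 and 13.** The benzylic C–phenyl bond is cut. This turns the remote stereocentre into the face selection of a conjugate addition to the acrylate 12, which a chiral rhodium–bisphosphine catalyst can control independently of ring B. Cutting the C8–benzylic bond instead would require a doubly ortho-substituted aryl nucleophile.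

**12 to 10 and 11, and 10 to 9.** The C8–vinyl bond and the C8–I bond are cut. In 9 the bulky silyl ether on O5 makes C6 and C8 unlike, so an electrophile should go to C8, between the methoxy group and the tied-back ring oxygen. The coupling with 11 is chosen to be base-free.

**9 to 8 (key disconnection).** The C2–C3 bond is cut to the diazo ketone 8, in which C2 is the methylene of an ortho ethoxy group. One bond, ring B and both ring stereocentres are gained in a step that needs neither acid nor base, which is what the cis isomer demands. A triisopropylsilyl ether is used on the other ortho oxygen rather than a smaller silyl group. It has no C–H bond alpha to oxygen, is less prone to migrate to an enolate oxygen or to hydrolyse during diazo formation, and shields C6 more strongly afterwards.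

**8 to 6 via 7.** The diazo group is traced to the propionyl CH2 of 6. A simple ketone does not accept a diazo group directly, so it is activated as the trifluoroacetyl derivative 7 and the activating group is lost during transfer.

**6 to 4 and 5; 4 to 2 and 3; 2 to 1.** The three oxygens of 1 are differentiated by their own reactivity. The para hydroxyl is the most acidic and is methylated first. The two ortho hydroxyls are equivalent, and after one is ethylated with 3 the other is held in a hydrogen bond, so it remains for silylation with 5.

## Alternatives that were turned down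

**Alternative 1: both rings from three alkynes.**
- Disconnection and key step: C4a–C8a, C5–C6 and C7–C8 are cut, giving an acyclic diyne that carries the C2–C3 stereodiad and a methoxy alkyne that carries the prenyl group. A rhodium-catalysed [2+2+2] cyclotrimerisation would give (2S,3R)-7-methoxy-5-[(4-methoxyphenyl)methoxy]-2,3-dimethyl-6-(3-methylbut-2-en-1-yl)chroman-4-one A1.
- For: it is the most convergent plan. It delivers the prenyl group at C6 and differentiated oxygens at C5 and C7 by construction. On this point it is stronger than the chosen route, which spends a desilylation, an iodination and a coupling on C6.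
- Against: the stereodiad must be built first in an open chain in which C3 is alpha to an ynone and beta to an oxygen, so it is prone to epimerisation and elimination. A secondary alkyl ethynyl ether can lose an alkene thermally to give a ketene, and a benzylic ynol ether can rearrange. Nothing in the structure enforces the orientation in which the unsymmetrical monoalkyne enters. In addition, A1 already holds the prenyl alkene when C8 still has to be functionalised with an electrophile.
- Comparison: the chosen strategy starts from an intact, inexpensive benzene ring, makes the stereocentres in the ring-closing step instead of carrying them, and adds the prenyl group after all electrophilic chemistry.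

**Alternative 2: polyketide-type Claisen closure of ring A.**
- Disconnection and key step: C4a–C5 is cut. A preformed cis-dimethyl dihydropyranone bearing a prenylated keto ester chain is folded by base so that C4a acylates, and tautomerisation gives (2S,3R)-5,7-dihydroxy-2,3-dimethyl-6-(3-methylbut-2-en-1-yl)chroman-4-one A2.
- For: the prenyl position is unambiguous, both phenols arrive unprotected, and C8 is left as the only free aromatic carbon. On ring A regiochemistry this is at least as strong as the chosen route.
- Against: the key step needs a strong base on a ring that has C3 alpha and O1 beta to a carbonyl, so the cis stereodiad is put at risk in the very step that should preserve it. C4a of a vinylogous ester is a weak nucleophile compared with the more acidic positions of the side chain. A2 then needs selective 7-O-methylation under base and C8 functionalisation next to the prenyl alkene, and the stereodiad still requires its own asymmetric synthesis.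
- Comparison: the chosen strategy creates the stereodiad under neutral conditions and never exposes it to base afterwards.

**Alternative 3: chiral-pool aryl ether and Friedel–Crafts acylation.**
- Disconnection and key step: C4–C4a is cut. 3,5-Dimethoxyphenol A5 is joined to a chiral-pool anti beta-hydroxy ester under Mitsunobu conditions with inversion, giving after hydrolysis (2R,3S)-3-(3,5-dimethoxyphenoxy)-2-methylbutanoic acid A4. Activation of the carboxyl group acylates the symmetric ring to give (2S,3R)-5,7-dimethoxy-2,3-dimethylchroman-4-one A3.
- For: the absolute and relative configuration come from a defined precursor and not from a catalyst's facial preference, the symmetric ring gives one acylation product, and no diazo compound or rhodium is needed. On cost, scale and certainty of configuration it is stronger than the chosen route.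
- Against: a Mitsunobu reaction at a secondary beta-hydroxy ester competes with elimination to the unsaturated ester. The acylation needs a strong protic or Lewis acid on an acid with an enolisable alpha centre and a beta-aryloxy leaving group, so C3 can epimerise and the aryl ether can be lost and re-added. A3 carries two methyl ethers, so O5 must later be freed by a chelating Lewis acid on the sensitive ketone.
- Comparison: the chosen strategy offers a ring closure at low temperature without acid or base, and an O5 protecting group that is different from the O7 methyl ether from the start and is removed by buffered fluoride.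

Key step: step 5

Assumption: the sense of induction of the two chiral rhodium catalysts is written as Rh2(S-PTTL)4 in step 5 (to be confirmed on a trial run) and (S)-BINAP in step 8 (alkene bound through its alpha-Si face, which for this (E)-aryl acrylate corresponds to the R benzylic centre); if either favours the mirror-image sense, its enantiomer is used and nothing else changes. Reagents 11 and 17 are taken as catalogue items.

## Route

Step 1
Reactants: 1 1-(2,4,6-trihydroxyphenyl)propan-1-one
Product: 2 1-(2,6-dihydroxy-4-methoxyphenyl)propan-1-one
Conditions: Me2SO4 (1.0 equiv), K2CO3 (1.0 equiv), acetone, rt to 40 °C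
Reagents that add atoms: dimethyl sulfate COS(=O)(=O)OC
Why: Williamson O-methylation; the 4-hydroxyl is para to the acyl group, the most acidic of the three and the only one never held in the hydrogen bond to the carbonyl, so one equivalent of base and electrophile should react there first, with over-methylation as the impurity to separate.

Step 2
Reactants: 2 1-(2,6-dihydroxy-4-methoxyphenyl)propan-1-one; 3 iodoethane
Product: 4 1-(2-ethoxy-6-hydroxy-4-methoxyphenyl)propan-1-one
Conditions: EtI (1.2 equiv), K2CO3 (1.2 equiv), acetone, reflux
Reagents that add atoms: none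
Why: Williamson O-ethylation; the two hydroxyls are equivalent by symmetry, and once one is ethylated the other is locked in the hydrogen bond to the ketone and its phenoxide is a poor nucleophile, so the reaction should stop at the monoether.

Step 3
Reactants: 4 1-(2-ethoxy-6-hydroxy-4-methoxyphenyl)propan-1-one; 5 triisopropylsilyl trifluoromethanesulfonate
Product: 6 1-[2-ethoxy-4-methoxy-6-(triisopropylsilyloxy)phenyl]propan-1-one
Conditions: 5 (1.2 equiv), 2,6-lutidine (2 equiv), CH2Cl2, 0 °C to rt
Reagents that add atoms: none
Why: O-silylation of a hydrogen-bonded phenol needs the silyl triflate, and the hindered pyridine base does not enolise the ketone. The triisopropylsilyl ether has no C–H bond alpha to oxygen, resists migration and hydrolysis in step 4 and later shields C6.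

Step 4
Reactants: 6 1-[2-ethoxy-4-methoxy-6-(triisopropylsilyloxy)phenyl]propan-1-one
Product: 8 2-diazo-1-[2-ethoxy-4-methoxy-6-(triisopropylsilyloxy)phenyl]propan-1-one, via trifluoroacetyl diketone 7 (not isolated)
Conditions: LiN(SiMe3)2 (1.1 equiv), THF, −78 °C; CF3CO2CH2CF3 (1.2 equiv), −78 °C; aq. NH4Cl; then MsN3 (1.5 equiv), Et3N (1.5 equiv), H2O (1 equiv), MeCN, rt
Reagents that add atoms: methanesulfonyl azide CS(=O)(=O)N=[N+]=[N-] (the two diazo nitrogens of 8); 2,2,2-trifluoroethyl trifluoroacetate O=C(OCC(F)(F)F)C(F)(F)F (the trifluoroacetyl group of 7 only)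
Why: Detrifluoroacetylative (Regitz-type deacylative) diazo transfer: the lithium enolate is C-acylated by the activated trifluoroacetate to 7, the enolate of 7 adds to the sulfonyl azide, and the sulfonamide nitrogen cleaves the electrophilic trifluoroacetyl group rather than the hindered, electron-rich aroyl group, leaving the diazo ketone.

Step 5
Reactants: 8 2-diazo-1-[2-ethoxy-4-methoxy-6-(triisopropylsilyloxy)phenyl]propan-1-one
Product: 9 (2S,3R)-7-methoxy-2,3-dimethyl-5-(triisopropylsilyloxy)chroman-4-one
Conditions: Rh2(S-PTTL)4 (1 mol %), toluene, 4 Å sieves, −40 to 0 °C, slow addition of 8; filtration through neutral silica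
Reagents that add atoms: none
Why: The dirhodium tetracarboxylate (divalent rhodium) attacks the diazo carbon of 8, nitrogen is lost, and the electrophilic carbenoid at the future C3 inserts into one C–H bond of the ether methylene through a three-centre, hydride-transfer-like transition state in which C3–C2 and C3–H form as rhodium leaves. The closest known reaction type is the dirhodium carboxylate-catalysed intramolecular C–H insertion of alpha-diazo ketones of ortho-alkoxyaryl ketones, which gives cis-2,3-disubstituted chroman-4-ones. Ring B closes in the 1,6 mode (carbenoid carbon, C4, C4a, C8a, O1, C2); the usually preferred 1,5 mode is absent because the fifth atom is the ether oxygen itself. C2 is fixed by which of the two enantiotopic methylene hydrogens migrates, a choice made by the chiral pocket of the four N-phthaloyl-tert-leucinate ligands. C3 is fixed in the same event by the carbenoid face that receives hydrogen and carbon; the compact transition state is expected to turn the ether methyl away from the ligand wall and leave the two methyl groups cis, the kinetic arrangement. Site selectivity is secured by the substrate: the ethoxy methylene is the only C–H bond alpha to oxygen within reach, its oxygen lone pair stabilises the positive charge building at C2, the silyl ether offers no such bond and a shielded oxygen, and the 4-methoxy group is out of range. The competing paths are the 1,2-hydride shift from the carbenoid methyl group and attack of the ethoxy oxygen on the carbenoid (oxonium ylide, then 1,2-shift), both disfavoured by the bulky carboxylate at low temperature. The neutral medium leaves C3 unenolised, so the cis isomer is not drained to the trans one.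

Step 6
Reactants: 9 (2S,3R)-7-methoxy-2,3-dimethyl-5-(triisopropylsilyloxy)chroman-4-one
Product: 10 (2S,3R)-8-iodo-7-methoxy-2,3-dimethyl-5-(triisopropylsilyloxy)chroman-4-one
Conditions: NIS (1.05 equiv), TFA (10 mol %), MeCN, 0 °C, dark
Reagents that add atoms: N-iodosuccinimide O=C1CCC(=O)N1I
Why: Electrophilic aromatic iodination; C6 lies between the methoxy group and the bulky silyl ether, C8 between the methoxy group and the tied-back ring oxygen, so iodine should enter at C8, the usual preference of 5-O-substituted 5,7-dioxygenated chromanones. Catalytic acid at 0 °C should not enolise C3 at a useful rate.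

Step 7
Reactants: 10 (2S,3R)-8-iodo-7-methoxy-2,3-dimethyl-5-(triisopropylsilyloxy)chroman-4-one; 11 ethyl (E)-3-(tributylstannyl)prop-2-enoate
Product: 12 ethyl (E)-3-[(2S,3R)-7-methoxy-2,3-dimethyl-4-oxo-5-(triisopropylsilyloxy)chroman-8-yl]prop-2-enoate
Conditions: Pd2(dba)3 (2.5 mol %), AsPh3 (20 mol %), CuI (10 mol %), NMP, 50 °C
Reagents that add atoms: none
Why: Stille coupling with retention of alkene geometry, preferred to a Heck reaction because it needs no base and so spares C3. CuI and the weakly bound arsine speed transmetalation of the electron-poor vinylstannane onto the hindered arylpalladium iodide.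

Step 8
Reactants: 12 ethyl (E)-3-[(2S,3R)-7-methoxy-2,3-dimethyl-4-oxo-5-(triisopropylsilyloxy)chroman-8-yl]prop-2-enoate; 13 phenylboronic acid
Product: 14 ethyl (3R)-3-[(2S,3R)-7-methoxy-2,3-dimethyl-4-oxo-5-(triisopropylsilyloxy)chroman-8-yl]-3-phenylpropanoate
Conditions: [Rh(OH)((S)-binap)]2 (3 mol %), 13 (3 equiv), dioxane/H2O 10:1, 50 °C
Reagents that add atoms: none
Why: Hayashi–Miyaura asymmetric 1,4-addition of an arylboronic acid to a beta-aryl acrylate, a known route to 3,3-diarylpropanoates; phenylrhodium adds to the alkene face selected by the (S)-BINAP quadrants (beta-Si face, R here because the chromanyl group outranks phenyl) and water hydrolyses the rhodium enolate. The hydroxo complex needs no added base, and the ring B stereocentres are too far away to interfere.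

Step 9
Reactants: 14 ethyl (3R)-3-[(2S,3R)-7-methoxy-2,3-dimethyl-4-oxo-5-(triisopropylsilyloxy)chroman-8-yl]-3-phenylpropanoate
Product: 15 ethyl (3R)-3-[(2S,3R)-5-hydroxy-7-methoxy-2,3-dimethyl-4-oxochroman-8-yl]-3-phenylpropanoate
Conditions: Bu4NF (1.1 equiv), AcOH (1.2 equiv), THF, 0 °C
Reagents that add atoms: none
Why: Fluoride cleavage of an aryl silyl ether, driven by the good phenoxide leaving group; acetic acid buffers the medium so that neither phenoxide nor fluoride acts as a base towards C3, and the ethyl ester is untouched.

Step 10
Reactants: 15 ethyl (3R)-3-[(2S,3R)-5-hydroxy-7-methoxy-2,3-dimethyl-4-oxochroman-8-yl]-3-phenylpropanoate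
Product: 16 ethyl (3R)-3-[(2S,3R)-5-hydroxy-6-iodo-7-methoxy-2,3-dimethyl-4-oxochroman-8-yl]-3-phenylpropanoate
Conditions: NIS (1.05 equiv), MeCN, 0 °C to rt, dark
Reagents that add atoms: N-iodosuccinimide O=C1CCC(=O)N1I
Why: Electrophilic iodination ortho to the free phenol; C6 is the only unsubstituted position of ring A and is activated by the 5-hydroxyl, the 7-methoxy group and O1, while the side-chain phenyl ring is unactivated.

Step 11
Reactants: 16 ethyl (3R)-3-[(2S,3R)-5-hydroxy-6-iodo-7-methoxy-2,3-dimethyl-4-oxochroman-8-yl]-3-phenylpropanoate; 17 tributyl(3-methylbut-2-en-1-yl)stannane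
Product: 18 ethyl (3R)-3-[(2S,3R)-5-hydroxy-7-methoxy-2,3-dimethyl-6-(3-methylbut-2-en-1-yl)-4-oxochroman-8-yl]-3-phenylpropanoate
Conditions: Pd(PPh3)4 (10 mol %), 17 (2.5 equiv), degassed toluene, 100 °C
Reagents that add atoms: none
Why: Stille allylation of an aryl iodide with a prenylstannane, widely used to put C-prenyl groups on oxygenated arenes; coupling at the unsubstituted alpha carbon of the stannane gives the linear prenyl group. The neutral, amine-free medium protects C3, and the hydrogen-bonded phenol should be tolerated.

Step 12
Reactants: 18 ethyl (3R)-3-[(2S,3R)-5-hydroxy-7-methoxy-2,3-dimethyl-6-(3-methylbut-2-en-1-yl)-4-oxochroman-8-yl]-3-phenylpropanoate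
Product: 20 (3R)-3-[(2S,3R)-5-hydroxy-7-methoxy-2,3-dimethyl-6-(3-methylbut-2-en-1-yl)-4-oxochroman-8-yl]-3-phenylpropanoic acid, via trimethylstannyl ester 19 (not isolated)
Conditions: Me3SnOH (5 equiv), ClCH2CH2Cl, 70 °C; then 0.01 M aq. HCl wash
Reagents that add atoms: trimethyltin hydroxide C[Sn](C)(C)O
Why: Trimethyltin hydroxide cleaves simple alkyl esters under near-neutral conditions by delivering hydroxide from tin to the ester carbonyl, giving the stannyl ester 19, which the dilute acid wash converts to the acid. This avoids the strong base that would epimerise C3 or open ring B and the strong acid that would cyclise the prenyl group onto the 5-hydroxyl.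

## Compound list

1 | 1-(2,4,6-trihydroxyphenyl)propan-1-one | CCC(=O)c1c(O)cc(O)cc1O | starting material
2 | 1-(2,6-dihydroxy-4-methoxyphenyl)propan-1-one | CCC(=O)c1c(O)cc(OC)cc1O | intermediate
3 | iodoethane | CCI | starting material
4 | 1-(2-ethoxy-6-hydroxy-4-methoxyphenyl)propan-1-one | CCOc1cc(OC)cc(O)c1C(=O)CC | intermediate
5 | triisopropylsilyl trifluoromethanesulfonate | CC(C)[Si](C(C)C)(C(C)C)OS(=O)(=O)C(F)(F)F | starting material
6 | 1-[2-ethoxy-4-methoxy-6-(triisopropylsilyloxy)phenyl]propan-1-one | CCOc1cc(OC)cc(O[Si](C(C)C)(C(C)C)C(C)C)c1C(=O)CC | intermediate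
7 | 1-[2-ethoxy-4-methoxy-6-(triisopropylsilyloxy)phenyl]-4,4,4-trifluoro-2-methylbutane-1,3-dione | CCOc1cc(OC)cc(O[Si](C(C)C)(C(C)C)C(C)C)c1C(=O)C(C)C(=O)C(F)(F)F | intermediate (not isolated)
8 | 2-diazo-1-[2-ethoxy-4-methoxy-6-(triisopropylsilyloxy)phenyl]propan-1-one | CCOc1cc(OC)cc(O[Si](C(C)C)(C(C)C)C(C)C)c1C(=O)C(C)=[N+]=[N-] | intermediate
9 | (2S,3R)-7-methoxy-2,3-dimethyl-5-(triisopropylsilyloxy)chroman-4-one | COc1cc2O[C@@H](C)[C@@H](C)C(=O)c2c(O[Si](C(C)C)(C(C)C)C(C)C)c1 | intermediate
10 | (2S,3R)-8-iodo-7-methoxy-2,3-dimethyl-5-(triisopropylsilyloxy)chroman-4-one | COc1cc(O[Si](C(C)C)(C(C)C)C(C)C)c2c(c1I)O[C@@H](C)[C@@H](C)C2=O | intermediate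
11 | ethyl (E)-3-(tributylstannyl)prop-2-enoate | CCOC(=O)/C=C/[Sn](CCCC)(CCCC)CCCC | starting material
12 | ethyl (E)-3-[(2S,3R)-7-methoxy-2,3-dimethyl-4-oxo-5-(triisopropylsilyloxy)chroman-8-yl]prop-2-enoate | CCOC(=O)/C=C/c1c(OC)cc(O[Si](C(C)C)(C(C)C)C(C)C)c2c1O[C@@H](C)[C@@H](C)C2=O | intermediate
13 | phenylboronic acid | OB(O)c1ccccc1 | starting material
14 | ethyl (3R)-3-[(2S,3R)-7-methoxy-2,3-dimethyl-4-oxo-5-(triisopropylsilyloxy)chroman-8-yl]-3-phenylpropanoate | COc1cc(O[Si](C(C)C)(C(C)C)C(C)C)c2c(c1[C@H](CC(=O)OCC)c1ccccc1)O[C@@H](C)[C@@H](C)C2=O | intermediate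
15 | ethyl (3R)-3-[(2S,3R)-5-hydroxy-7-methoxy-2,3-dimethyl-4-oxochroman-8-yl]-3-phenylpropanoate | COc1cc(O)c2c(c1[C@H](CC(=O)OCC)c1ccccc1)O[C@@H](C)[C@@H](C)C2=O | intermediate
16 | ethyl (3R)-3-[(2S,3R)-5-hydroxy-6-iodo-7-methoxy-2,3-dimethyl-4-oxochroman-8-yl]-3-phenylpropanoate | COc1c(I)c(O)c2c(c1[C@H](CC(=O)OCC)c1ccccc1)O[C@@H](C)[C@@H](C)C2=O | intermediate
17 | tributyl(3-methylbut-2-en-1-yl)stannane | CC(C)=CC[Sn](CCCC)(CCCC)CCCC | starting material
18 | ethyl (3R)-3-[(2S,3R)-5-hydroxy-7-methoxy-2,3-dimethyl-6-(3-methylbut-2-en-1-yl)-4-oxochroman-8-yl]-3-phenylpropanoate | COc1c(CC=C(C)C)c(O)c2c(c1[C@H](CC(=O)OCC)c1ccccc1)O[C@@H](C)[C@@H](C)C2=O | intermediate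
19 | trimethylstannyl (3R)-3-[(2S,3R)-5-hydroxy-7-methoxy-2,3-dimethyl-6-(3-methylbut-2-en-1-yl)-4-oxochroman-8-yl]-3-phenylpropanoate | COc1c(CC=C(C)C)c(O)c2c(c1[C@H](CC(=O)O[Sn](C)(C)C)c1ccccc1)O[C@@H](C)[C@@H](C)C2=O | intermediate (not isolated)
20 | (3R)-3-[(2S,3R)-5-hydroxy-7-methoxy-2,3-dimethyl-6-(3-methylbut-2-en-1-yl)-4-oxochroman-8-yl]-3-phenylpropanoic acid | COc1c(CC=C(C)C)c(O)c2c(c1[C@H](CC(=O)O)c1ccccc1)O[C@@H](C)[C@@H](C)C2=O | target

## Step count and least certain steps

Total step count: 12. Longest linear sequence: 12 steps (1 to 20); 3, 5, 11, 13 and 17 are purchased.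

**Step 5 (key step).** The carbenoid may be diverted before it inserts, by attack of the ethoxy oxygen (oxonium ylide and 1,2-shift) or by 1,2-hydride shift from its methyl group. Enantioface discrimination may also be weak, because the aryl ketone is twisted out of conjugation by its two ortho substituents. The fallback forms O1–C2 instead of C2–C3. It sets out from 2 and returns at 9.
- Both phenols of 2 are silylated with 5 and 2,6-lutidine to give 1-[4-methoxy-2,6-bis(triisopropylsilyloxy)phenyl]propan-1-one F1.
- Aldol addition of its lithium enolate to acetaldehyde at −78 °C gives 3-hydroxy-1-[4-methoxy-2,6-bis(triisopropylsilyloxy)phenyl]-2-methylbutan-1-one F2.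
- Dehydration with catalytic toluenesulfonic acid in toluene gives (E)-1-[4-methoxy-2,6-bis(triisopropylsilyloxy)phenyl]-2-methylbut-2-en-1-one F3.
- One equivalent of acetic acid-buffered Bu4NF at −20 °C removes one of the two equivalent silyl groups to give (E)-1-[2-hydroxy-4-methoxy-6-(triisopropylsilyloxy)phenyl]-2-methylbut-2-en-1-one F4.
- A cinchona alkaloid (quinine or quinidine, whichever gives the 2S,3R sense) in chlorobenzene at room temperature then closes ring B by intramolecular oxa-Michael addition with enantioselective protonation, a known entry to cis-2,3-dimethylchroman-4-ones from ortho-tigloyl phenols.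

**Step 8.** The beta carbon carries a 2,6-dioxygenated aryl group twisted out of the alkene plane, so insertion into the phenyl–rhodium bond may be slower than hydrolysis of that bond, and facial discrimination may be eroded. The fallback uses auxiliary control and an organocopper reagent. It sets out from 12 and returns at 14.
- Me3SnOH cleaves the ester to (E)-3-[(2S,3R)-7-methoxy-2,3-dimethyl-4-oxo-5-(triisopropylsilyloxy)chroman-8-yl]prop-2-enoic acid F5.
- Pivaloyl chloride and triethylamine at −20 °C give the mixed pivalic anhydride F6.
- The lithium salt of (4S)-4-phenyl-1,3-oxazolidin-2-one at −78 °C gives (4S)-3-[(E)-3-[(2S,3R)-7-methoxy-2,3-dimethyl-4-oxo-5-(triisopropylsilyloxy)chroman-8-yl]prop-2-enoyl]-4-phenyl-1,3-oxazolidin-2-one F7.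
- PhMgBr with CuBr·SMe2 in THF at −40 °C adds phenyl to the chelated s-cis imide from the face opposite the auxiliary phenyl group, which is the R sense here, giving (4S)-3-[(3R)-3-[(2S,3R)-7-methoxy-2,3-dimethyl-4-oxo-5-(triisopropylsilyloxy)chroman-8-yl]-3-phenylpropanoyl]-4-phenyl-1,3-oxazolidin-2-one F8.
- Sm(OTf)3-catalysed ethanolysis releases 14.

**Step 4.** The silyl group may migrate from the phenol oxygen to the enolate oxygen, the hindered enolate may be acylated on oxygen instead of carbon, and the aryl silyl ether may be partly lost in aqueous triethylamine. The fallback avoids any enolate. It sets out from 6 and returns at 8.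
- Riley oxidation with SeO2 in aqueous dioxane gives 1-[2-ethoxy-4-methoxy-6-(triisopropylsilyloxy)phenyl]propane-1,2-dione F9.
- Tosylhydrazide condenses at the unhindered C2 carbonyl to give N'-[1-[2-ethoxy-4-methoxy-6-(triisopropylsilyloxy)phenyl]-1-oxopropan-2-ylidene]-4-methylbenzenesulfonohydrazide F10.
- Triethylamine in CH2Cl2 eliminates sulfinate (Bamford–Stevens-type) to give 8.

**Step 11.** Allylic transposition may place the aryl group on the tertiary carbon of the allyl unit, the stannane may be protonated by the phenol, and oxidative addition at the doubly ortho-substituted iodide may be slow. The fallback separates C–C bond formation from installation of the trisubstituted alkene. It sets out from 16 and returns at 18.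
- Stille coupling with allyltributylstannane, which has no regiochemical ambiguity, gives ethyl (3R)-3-[(2S,3R)-5-hydroxy-7-methoxy-2,3-dimethyl-4-oxo-6-(prop-2-en-1-yl)chroman-8-yl]-3-phenylpropanoate F11.
- Cross-metathesis with excess 2-methylbut-2-ene and the second-generation Grubbs catalyst in CH2Cl2 at 40 °C gives 18.

**Step 12.** Ester cleavage may be slow, and prolonged heating may then erode the cis configuration at C3 through enolisation or ring opening and reclosure. The fallback frees the acid before the prenyl group is present, where acid catalysis is permissible. It sets out from 15 and returns at 20.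
- Hydrolysis with 2 M HCl in dioxane at 50 °C, where neither a phenoxide nor an enolate is formed, gives (3R)-3-[(2S,3R)-5-hydroxy-7-methoxy-2,3-dimethyl-4-oxochroman-8-yl]-3-phenylpropanoic acid F12.
- NIS in MeCN gives (3R)-3-[(2S,3R)-5-hydroxy-6-iodo-7-methoxy-2,3-dimethyl-4-oxochroman-8-yl]-3-phenylpropanoic acid F13.
- Stille coupling with a threefold excess of 17 (Pd(PPh3)4, toluene, 100 °C) gives 20; the excess compensates for protodestannylation by the acid.

## Further compounds

F1 | step 5 | 1-[4-methoxy-2,6-bis(triisopropylsilyloxy)phenyl]propan-1-one | CCC(=O)c1c(O[Si](C(C)C)(C(C)C)C(C)C)cc(OC)cc1O[Si](C(C)C)(C(C)C)C(C)C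
F2 | step 5 | 3-hydroxy-1-[4-methoxy-2,6-bis(triisopropylsilyloxy)phenyl]-2-methylbutan-1-one (diastereomer mixture) | CC(O)C(C)C(=O)c1c(O[Si](C(C)C)(C(C)C)C(C)C)cc(OC)cc1O[Si](C(C)C)(C(C)C)C(C)C
F3 | step 5 | (E)-1-[4-methoxy-2,6-bis(triisopropylsilyloxy)phenyl]-2-methylbut-2-en-1-one | C/C=C(\C)C(=O)c1c(O[Si](C(C)C)(C(C)C)C(C)C)cc(OC)cc1O[Si](C(C)C)(C(C)C)C(C)C
F4 | step 5 | (E)-1-[2-hydroxy-4-methoxy-6-(triisopropylsilyloxy)phenyl]-2-methylbut-2-en-1-one | C/C=C(\C)C(=O)c1c(O)cc(OC)cc1O[Si](C(C)C)(C(C)C)C(C)C
F5 | step 8 | (E)-3-[(2S,3R)-7-methoxy-2,3-dimethyl-4-oxo-5-(triisopropylsilyloxy)chroman-8-yl]prop-2-enoic acid | COc1cc(O[Si](C(C)C)(C(C)C)C(C)C)c2c(c1/C=C/C(=O)O)O[C@@H](C)[C@@H](C)C2=O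
F6 | step 8 | (E)-3-[(2S,3R)-7-methoxy-2,3-dimethyl-4-oxo-5-(triisopropylsilyloxy)chroman-8-yl]prop-2-enoic 2,2-dimethylpropanoic anhydride | COc1cc(O[Si](C(C)C)(C(C)C)C(C)C)c2c(c1/C=C/C(=O)OC(=O)C(C)(C)C)O[C@@H](C)[C@@H](C)C2=O
F7 | step 8 | (4S)-3-[(E)-3-[(2S,3R)-7-methoxy-2,3-dimethyl-4-oxo-5-(triisopropylsilyloxy)chroman-8-yl]prop-2-enoyl]-4-phenyl-1,3-oxazolidin-2-one | COc1cc(O[Si](C(C)C)(C(C)C)C(C)C)c2c(c1/C=C/C(=O)N1[C@@H](c3ccccc3)COC1=O)O[C@@H](C)[C@@H](C)C2=O
F8 | step 8 | (4S)-3-[(3R)-3-[(2S,3R)-7-methoxy-2,3-dimethyl-4-oxo-5-(triisopropylsilyloxy)chroman-8-yl]-3-phenylpropanoyl]-4-phenyl-1,3-oxazolidin-2-one | COc1cc(O[Si](C(C)C)(C(C)C)C(C)C)c2c(c1[C@H](CC(=O)N1[C@@H](c3ccccc3)COC1=O)c1ccccc1)O[C@@H](C)[C@@H](C)C2=O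
F9 | step 4 | 1-[2-ethoxy-4-methoxy-6-(triisopropylsilyloxy)phenyl]propane-1,2-dione | CCOc1cc(OC)cc(O[Si](C(C)C)(C(C)C)C(C)C)c1C(=O)C(C)=O
F10 | step 4 | N'-[1-[2-ethoxy-4-methoxy-6-(triisopropylsilyloxy)phenyl]-1-oxopropan-2-ylidene]-4-methylbenzenesulfonohydrazide | CCOc1cc(OC)cc(O[Si](C(C)C)(C(C)C)C(C)C)c1C(=O)C(C)=NNS(=O)(=O)c1ccc(C)cc1
F11 | step 11 | ethyl (3R)-3-[(2S,3R)-5-hydroxy-7-methoxy-2,3-dimethyl-4-oxo-6-(prop-2-en-1-yl)chroman-8-yl]-3-phenylpropanoate | COc1c(CC=C)c(O)c2c(c1[C@H](CC(=O)OCC)c1ccccc1)O[C@@H](C)[C@@H](C)C2=O
F12 | step 12 | (3R)-3-[(2S,3R)-5-hydroxy-7-methoxy-2,3-dimethyl-4-oxochroman-8-yl]-3-phenylpropanoic acid | COc1cc(O)c2c(c1[C@H](CC(=O)O)c1ccccc1)O[C@@H](C)[C@@H](C)C2=O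
F13 | step 12 | (3R)-3-[(2S,3R)-5-hydroxy-6-iodo-7-methoxy-2,3-dimethyl-4-oxochroman-8-yl]-3-phenylpropanoic acid | COc1c(I)c(O)c2c(c1[C@H](CC(=O)O)c1ccccc1)O[C@@H](C)[C@@H](C)C2=O
A1 | alternative 1 | (2S,3R)-7-methoxy-5-[(4-methoxyphenyl)methoxy]-2,3-dimethyl-6-(3-methylbut-2-en-1-yl)chroman-4-one | COc1cc2O[C@@H](C)[C@@H](C)C(=O)c2c(OCc2ccc(OC)cc2)c1CC=C(C)C
A2 | alternative 2 | (2S,3R)-5,7-dihydroxy-2,3-dimethyl-6-(3-methylbut-2-en-1-yl)chroman-4-one | Oc1cc2O[C@@H](C)[C@@H](C)C(=O)c2c(O)c1CC=C(C)C
A3 | alternative 3 | (2S,3R)-5,7-dimethoxy-2,3-dimethylchroman-4-one | COc1cc2O[C@@H](C)[C@@H](C)C(=O)c2c(OC)c1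
A4 | alternative 3 | (2R,3S)-3-(3,5-dimethoxyphenoxy)-2-methylbutanoic acid | COc1cc(OC)cc(O[C@@H](C)[C@@H](C)C(=O)O)c1
A5 | alternative 3 | 3,5-dimethoxyphenol | COc1cc(O)cc(OC)c1
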